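The route rests on cutting the central C7′–C8′ bond (chain numbered outward from the ring) of the unbranched tetradecyl chain on C2 of the quinolin-4(1H)-one ring. This bond joins two alike, non-polarised CH2 groups. Both carbons are therefore generated as primary radicals from carboxylates. A mixed Kolbe electrolysis of 8-(1-methyl-4-oxo-1,4-dihydroquinolin-2-yl)octanoic acid with excess octanoic acid expels two CO2 and delivers the finished alkaloid in one operation, with no residual functionality to remove. The step exploits the six-methylene spacer (C1′–C6′) that insulates the radical at C7′ from the bicyclic vinylogous amide, and the absence of stereocentres. The precursor acid comes in one step from lateral lithiation of the C2-methyl group of 1,2-dimethylquinolin-4(1H)-one.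

Key step: step 2

Remark: 1, 2 and 6 are taken as catalogue compounds; the target has no stereocentre and no double-bond geometry, so no step has to control configuration.

Step 1
Reactants: 1 1,2-dimethylquinolin-4(1H)-one; 2 7-bromoheptanoic acid
Product: 5 8-(1-methyl-4-oxo-1,4-dihydroquinolin-2-yl)octanoic acid, via lithium dienolate 3 (not isolated), via lithium 7-bromoheptanoate 4 (not isolated)
Conditions: 1 (1.2 equiv), LDA (1.2 equiv), THF, −78 °C; then 2 pre-treated with LDA (1.0 equiv) in THF–DMPU, −78 °C → rt; aq. HCl to pH 4
Reagents that add atoms: none
Why: Lateral (vinylogous) deprotonation of the C2-methyl group gives the extended lithium dienolate 3, which undergoes SN2 alkylation at its exocyclic carbon because only this restores the aromatic 4-quinolone, while the acid partner travels as the inert lithium carboxylate 4, as in the known alkylation of carbanions with ω-bromoalkanoate salts; no stereocentre is formed.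

Step 2
Reactants: 5 8-(1-methyl-4-oxo-1,4-dihydroquinolin-2-yl)octanoic acid; 6 octanoic acid
Product: 9 1-methyl-2-tetradecylquinolin-4(1H)-one, via quinolonylheptyl radical 7 (not isolated), via heptyl radical 8 (not isolated)
Conditions: Pt anode/Pt cathode, undivided cell, constant current ca. 0.3 A cm⁻², 6 (8 equiv), KOH (5 mol% of total acid), MeOH, 40 °C, stopped when the electrolyte turns slightly basic
Reagents that add atoms: none
Why: At the platinum anode both carboxylates, held in a dense adsorbed layer at high current density, lose one electron and then CO2 to give the primary radicals 7 and 8 side by side, and their combination forms the C7′–C8′ bond (mixed Kolbe electrolysis, the classical way to long unbranched chains from two fatty acids). Two carbons that are both latent donors in polar terms are thus joined with no activating group left behind, so the product of the step is the target itself. No ring is closed and no stereocentre is formed. The cross/homo selectivity is statistical and is secured by the large excess of cheap 6, so that nearly every radical 7 should meet a radical 8, and the non-polar hydrocarbon homodimer of 8 should separate easily from the polar quinolone on silica gel. The radical pathway is favoured over two-electron oxidation (Hofer–Moest) because both radicals are unbranched, primary and free of α-donors, and because smooth Pt, weakly acidic MeOH and high current density are used. The methylenes C1′–C6′ keep C7′ away from ring atoms C2 and C3 (no favourable cyclisation or hydrogen transfer), the carboxylate layer should shield the vinylogous amide ring from the anode, and proton discharge at the Pt cathode is far easier than reduction of the quinolone.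

Compound list
1 | 1,2-dimethylquinolin-4(1H)-one | Cc1cc(=O)c2ccccc2n1C | starting material
2 | 7-bromoheptanoic acid | OC(=O)CCCCCCBr | starting material
3 | lithium dienolate of 1 (lithium 1-methyl-2-methylidene-1,2-dihydroquinolin-4-olate) | [Li+].[O-]C1=CC(=C)N(C)c2ccccc21 | intermediate
4 | lithium 7-bromoheptanoate | [Li+].[O-]C(=O)CCCCCCBr | intermediate
5 | 8-(1-methyl-4-oxo-1,4-dihydroquinolin-2-yl)octanoic acid | OC(=O)CCCCCCCc1cc(=O)c2ccccc2n1C | intermediate
6 | octanoic acid | CCCCCCCC(=O)O | starting material
7 | 7-(1-methyl-4-oxo-1,4-dihydroquinolin-2-yl)heptyl radical | [CH2]CCCCCCc1cc(=O)c2ccccc2n1C | intermediate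
8 | heptyl radical | CCCCCC[CH2] | intermediate
9 | 1-methyl-2-tetradecylquinolin-4(1H)-one | CCCCCCCCCCCCCCc1cc(=O)c2ccccc2n1C | target

Total step count: 2
Longest linear sequence: 2

Steps most likely to fail (the route has only two steps, so both are ranked and there is no third):

1. Step 2.
What may go wrong:
- direct anodic oxidation of the electron-rich quinolone ring in competition with the carboxylates;
- further oxidation of the primary radicals to cations, with capture by methanol;
- disproportionation of the radicals;
- fouling of the anode by the hydrocarbon that separates.

The fallback sets out from 5 and comes back at 9. It replaces the oxidation by a reductive, nickel-catalysed decarboxylative alkyl–alkyl cross-coupling (Negishi type). 5 is esterified with N-hydroxyphthalimide (DIC, cat. DMAP, CH2Cl2) to the redox-active ester 1,3-dioxoisoindolin-2-yl 8-(1-methyl-4-oxo-1,4-dihydroquinolin-2-yl)octanoate F1. Heptylmagnesium bromide and ZnCl2 (0.5 equiv, THF) give diheptylzinc F2. NiCl2·glyme with 4,4′-di-tert-butyl-2,2′-bipyridine in THF–DMF at rt should then couple F1 with F2 to give 9. The same C7′–C8′ bond is formed, the coupling is not statistical, and the quinolone never meets an anode.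

2. Step 1.
What may go wrong: the lithium carboxylate may stay undissolved, so that the SN2 step becomes slower than proton exchange between product and dienolate. This would lead to double alkylation at C1′ and to recovered 1.

The fallback sets out from 1 by way of 3 and comes back at 5. The carboxyl group is carried as a neutral, soluble ester and is unveiled in a separate operation. 3 is alkylated with commercial ethyl 7-bromoheptanoate (THF–DMPU, −78 °C to 0 °C) to give ethyl 8-(1-methyl-4-oxo-1,4-dihydroquinolin-2-yl)octanoate F3. Saponification (LiOH, THF–H2O, rt; then pH 4) gives 5.

Further compounds
F1 | step 2 | 1,3-dioxoisoindolin-2-yl 8-(1-methyl-4-oxo-1,4-dihydroquinolin-2-yl)octanoate | O=C(CCCCCCCc1cc(=O)c2ccccc2n1C)ON1C(=O)c2ccccc2C1=O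
F2 | step 2 | diheptylzinc | CCCCCCC[Zn]CCCCCCC
F3 | step 1 | ethyl 8-(1-methyl-4-oxo-1,4-dihydroquinolin-2-yl)octanoate | CCOC(=O)CCCCCCCc1cc(=O)c2ccccc2n1C
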